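The 1,2-dioxane (O1–O2–C3–C4–C5–C6; C3 bears CH2CO2Me, C4 and C6 an ethyl group) is cut across C5–C6 and O2–C3, a [3+3] disconnection. The key step joins a peroxycarbenium ion, +C6–O1–O2–SiEt3, released from a ketone-derived silyl peroxyketal that already carries the dienyl side chain, with a siloxycyclopropane that hides C3–C4–C5 as a homoenolate. Its CH2 (C5) attacks C6, the three-membered ring opens to a C3 oxocarbenium ion, and O2 closes the six-membered ring. The step exploits the 1,3-relation of the ring CH2 (C5) and the oxygen-bearing C3 across C4. C4 is set by catalysis; C6 (key step, modest bias) and C3 (closing silane reduction) are relayed from it.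

Key step: step 11

Numbering used below: ring O1, O2, C3, C4, C5, C6; side chain C7=C8(Me)–C9H2–C10H(Et)–C11=C12–C13–C14.

The enantiomer of the dipeptide ligand of step 10 is chosen to deliver CH2 to the enol ether face that gives (1R,2R)-17.

Step 1
Reactants: 1 (E)-pent-2-enal
Product: 2 (3R,4E)-hept-4-en-3-ol
Conditions: Et2Zn, (2R)-(+)-3-exo-(dimethylamino)isoborneol (5 mol%), toluene, 0 °C; then 1 M HCl
Reagents that add atoms: diethylzinc, CC[Zn]CC
Why: Amino-alcohol-catalysed enantioselective 1,2-addition of a dialkylzinc to an enal, in which the (2R)-ligand should steer ethyl to the carbonyl face that gives the R carbinol (mirror image of the usual (2S)-ligand/S-alcohol pairing).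

Step 2
Reactants: 2 (3R,4E)-hept-4-en-3-ol
Product: 4 ethyl (3R,4E)-3-ethylhept-4-enoate, via ketene acetal 3 (not isolated)
Conditions: MeC(OEt)3, EtCO2H (cat.), 140 °C, ethanol distilled off
Reagents that add atoms: triethyl orthoacetate, CC(OCC)(OCC)OCC
Why: Johnson–Claisen rearrangement through a chair transition state with the carbinol ethyl group equatorial, which should transfer the C–O stereocentre suprafacially to the new C–C stereocentre (the later C10, R) and give the E alkene.

Step 3
Reactants: 4 ethyl (3R,4E)-3-ethylhept-4-enoate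
Product: 5 (3R,4E)-3-ethylhept-4-enal
Conditions: iBu2AlH, CH2Cl2, −78 °C; then aq. potassium sodium tartrate
Reagents that add atoms: none
Why: Partial reduction of an ester to the aldehyde through the aluminium hemiacetal that is stable at low temperature; the stereocentre is β to the carbonyl group and cannot epimerise.

Step 4
Reactants: 5 (3R,4E)-3-ethylhept-4-enal
Product: 6 (4R,5E)-4-ethyloct-5-en-1-yne
Conditions: dimethyl (1-diazo-2-oxopropyl)phosphonate, K2CO3, MeOH, 0 °C to rt
Reagents that add atoms: dimethyl (1-diazo-2-oxopropyl)phosphonate, CC(=O)C(=[N+]=[N-])P(=O)(OC)OC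
Why: Ohira–Bestmann homologation of an aldehyde to the terminal alkyne under mild base, which leaves the remote stereocentre and the E alkene untouched.

Step 5
Reactants: 6 (4R,5E)-4-ethyloct-5-en-1-yne
Product: 8 (4E,7R,8E)-7-ethyl-5-methylundeca-4,8-dien-3-one, via alkenylalane 7 (not isolated)
Conditions: Me3Al, Cp2ZrCl2 (0.2 equiv), CH2Cl2, 0 °C to rt; then EtCOCl, Pd(PPh3)4 (5 mol%), THF, 0 °C; then 1 M HCl
Reagents that add atoms: trimethylaluminium, C[Al](C)C; propanoyl chloride, CCC(Cl)=O
Why: Negishi zirconium-catalysed syn carboalumination puts methyl on the internal alkyne carbon cis to aluminium, and the palladium-catalysed acylation of the alkenylalane goes with retention, so the trisubstituted enone should be E.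

Step 6
Reactants: 8 (4E,7R,8E)-7-ethyl-5-methylundeca-4,8-dien-3-one
Product: 10 (4E,7R,8E)-7-ethyl-3-hydroperoxy-3-methoxy-5-methylundeca-4,8-diene (both epimers at C3 of the chain), via dimethyl ketal 9 (not isolated)
Conditions: HC(OMe)3, MeOH, pyridinium p-toluenesulfonate (cat.), 0 °C; then anhydrous H2O2 in Et2O, −20 °C
Reagents that add atoms: trimethyl orthoformate, COC(OC)OC; hydrogen peroxide, OO
Why: Ketalisation followed by acid-catalysed peroxyketal exchange, in which H2O2 should capture the alkoxy-allyl cation kinetically at the oxygen-bearing carbon; the new ketal centre is of no consequence because it becomes planar in step 11.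

Step 7
Reactants: 10 (4E,7R,8E)-7-ethyl-3-hydroperoxy-3-methoxy-5-methylundeca-4,8-diene
Product: 11 triethyl{[(4E,7R,8E)-7-ethyl-3-methoxy-5-methylundeca-4,8-dien-3-yl]peroxy}silane
Conditions: Et3SiCl, imidazole, DMF, 0 °C
Reagents that add atoms: chlorotriethylsilane, CC[Si](Cl)(CC)CC
Why: O-silylation of a hydroperoxide with a chlorosilane and imidazole, basic conditions under which the acid-labile peroxyketal should survive.

Step 8
Reactants: 12 Meldrum's acid (2,2-dimethyl-1,3-dioxane-4,6-dione); 13 (E)-but-2-enoyl chloride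
Product: 15 methyl (4E)-3-oxohex-4-enoate, via acyl Meldrum's acid 14 (not isolated)
Conditions: pyridine, CH2Cl2, 0 °C; then MeOH, reflux
Reagents that add atoms: methanol, CO
Why: C-acylation of Meldrum's acid and methanolysis of the acyl derivative with loss of acetone and CO2, the standard route to β-keto esters.

Step 9
Reactants: 15 methyl (4E)-3-oxohex-4-enoate
Product: 16 methyl (3Z)-3-(triethylsilyloxy)hex-3-enoate
Conditions: Et3SiH, RhCl(PPh3)3 (1 mol%), THF, 50 °C
Reagents that add atoms: triethylsilane, CC[SiH](CC)CC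
Why: Rhodium-catalysed 1,4-hydrosilylation of the enone through its s-cis conformer, which should give the Z silyl enol ether regiospecifically on the side remote from the ester.

Step 10
Reactants: 16 methyl (3Z)-3-(triethylsilyloxy)hex-3-enoate
Product: 17 methyl 2-[(1R,2R)-2-ethyl-1-(triethylsilyloxy)cyclopropyl]acetate (ethyl cis to OSiEt3)
Conditions: Et2Zn, CH2I2, N-Boc-Val-Pro-OMe (0.25 equiv, L,L or D,D enantiomer as required for 17), CH2Cl2, −40 °C; then aq. NH4Cl
Reagents that add atoms: diiodomethane, ICI
Why: Catalytic asymmetric Simmons–Smith cyclopropanation of a silyl enol ether; the stereospecific syn addition keeps OSiEt3 and ethyl cis, and the chiral zinc carbenoid selects the alkene face, which sets the later C4 (R).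

Step 11
Reactants: 11 triethyl{[(4E,7R,8E)-7-ethyl-3-methoxy-5-methylundeca-4,8-dien-3-yl]peroxy}silane; 17 methyl 2-[(1R,2R)-2-ethyl-1-(triethylsilyloxy)cyclopropyl]acetate
Product: 20 methyl 2-[(3R,4R,6S)-4,6-diethyl-6-[(1E,4R,5E)-4-ethyl-2-methylocta-1,5-dien-1-yl]-3-(triethylsilyloxy)-1,2-dioxan-3-yl]acetate, via peroxycarbenium triflate 18 (not isolated), via oxocarbenium triflate 19 (not isolated)
Conditions: TMSOTf (0.2 equiv), 2,6-di-tert-butyl-4-methylpyridine, CH2Cl2, −78 °C
Reagents that add atoms: none
Why: Proposed new method: TMSOTf ionises the C6–OMe bond of 11 to the peroxycarbenium ion 18; the unsubstituted cyclopropane CH2 (C5) of 17 attacks C6 as a σ-nucleophile while the C5–C3 bond opens under the push of the siloxy oxygen, and the C3 silyloxocarbenium ion 19 is captured by the silylated peroxide oxygen O2, whose Et3Si+ carries the chain (net loss of MeOSiEt3). The closest known reaction types are the Lewis-acid annulation of silyl peroxyketals with alkenes to 1,2-dioxolanes, the Mukaiyama-type addition of silyl enol ethers to peroxycarbenium ions and the homoenolate ring opening of siloxycyclopropanes by electrophiles; a siloxycyclopropane as the three-carbon partner of a peroxycarbenium ion is not known. The 1,2-dioxane closes by 6-exo-trig attack of O2 on the exocyclic C3=O+ bond. C4 is carried in unchanged because no bond to it is made or broken; C6 is set in the C–C bond formation, where the ethyl group that C4 holds on one face of the cyclopropane next to C5 should turn the planar β,β-disubstituted alkenyl group of the cation away from that face in an open staggered transition state, only a modest bias toward 6S, so the 6R epimer (a ring diastereomer) is removed by chromatography after step 12; the C3 ketal centre follows the anomeric effect and is erased in step 12. The step needs attack at C6 and not at the allyl terminus C8, which the higher charge at the oxygen-bearing carbon and the full substitution of C8 should secure, and cleavage of the C5–C3 and not the C4–C3 bond, which the unhindered CH2 should secure.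

Step 12
Reactants: 20 methyl 2-[(3R,4R,6S)-4,6-diethyl-6-[(1E,4R,5E)-4-ethyl-2-methylocta-1,5-dien-1-yl]-3-(triethylsilyloxy)-1,2-dioxan-3-yl]acetate
Product: 22 methyl 2-[(3S,4R,6S)-4,6-diethyl-6-[(1E,4R,5E)-4-ethyl-2-methylocta-1,5-dien-1-yl]-1,2-dioxan-3-yl]acetate (target), via ring peroxycarbenium triflate 21 (not isolated)
Conditions: Et3SiH, TMSOTf (0.3 equiv), CH2Cl2, −78 °C; chromatography to remove the C6 epimer
Reagents that add atoms: none
Why: Silane reduction (ionic hydrogenation) of the ketal through the ring peroxycarbenium ion; hydride should enter axially on the half-chair that keeps the C4 ethyl group pseudoequatorial, so H-3 ends anti to H-4 and CH2CO2Me equatorial, trans to the C4 ethyl group (3S).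

Compound list
1 | (E)-pent-2-enal | CC/C=C/C=O | starting material
2 | (3R,4E)-hept-4-en-3-ol | CC/C=C/[C@H](O)CC | intermediate
3 | (3R,4E)-3-[(1-ethoxyethenyl)oxy]hept-4-ene (ketene acetal, not isolated) | CC/C=C/[C@H](OC(=C)OCC)CC | intermediate
4 | ethyl (3R,4E)-3-ethylhept-4-enoate | CC/C=C/[C@H](CC)CC(=O)OCC | intermediate
5 | (3R,4E)-3-ethylhept-4-enal | CC/C=C/[C@H](CC)CC=O | intermediate
6 | (4R,5E)-4-ethyloct-5-en-1-yne | CC/C=C/[C@H](CC)CC#C | intermediate
7 | [(1E,4R,5E)-4-ethyl-2-methylocta-1,5-dien-1-yl]dimethylalane (not isolated) | CC/C=C/[C@H](CC)C/C(C)=C/[Al](C)C | intermediate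
8 | (4E,7R,8E)-7-ethyl-5-methylundeca-4,8-dien-3-one | CC/C=C/[C@H](CC)C/C(C)=C/C(=O)CC | intermediate
9 | (4E,7R,8E)-7-ethyl-3,3-dimethoxy-5-methylundeca-4,8-diene (not isolated) | CC/C=C/[C@H](CC)C/C(C)=C/C(OC)(OC)CC | intermediate
10 | (4E,7R,8E)-7-ethyl-3-hydroperoxy-3-methoxy-5-methylundeca-4,8-diene (both C3 epimers) | CC/C=C/[C@H](CC)C/C(C)=C/C(OC)(OO)CC | intermediate
11 | triethyl{[(4E,7R,8E)-7-ethyl-3-methoxy-5-methylundeca-4,8-dien-3-yl]peroxy}silane (both C3 epimers) | CC/C=C/[C@H](CC)C/C(C)=C/C(OC)(OO[Si](CC)(CC)CC)CC | intermediate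
12 | Meldrum's acid (2,2-dimethyl-1,3-dioxane-4,6-dione) | CC1(C)OC(=O)CC(=O)O1 | starting material
13 | (E)-but-2-enoyl chloride | C/C=C/C(Cl)=O | starting material
14 | 5-[(2E)-1-hydroxybut-2-en-1-ylidene]-2,2-dimethyl-1,3-dioxane-4,6-dione (not isolated) | C/C=C/C(O)=C1C(=O)OC(C)(C)OC1=O | intermediate
15 | methyl (4E)-3-oxohex-4-enoate | C/C=C/C(=O)CC(=O)OC | intermediate
16 | methyl (3Z)-3-(triethylsilyloxy)hex-3-enoate | CC/C=C(/CC(=O)OC)O[Si](CC)(CC)CC | intermediate
17 | methyl 2-[(1R,2R)-2-ethyl-1-(triethylsilyloxy)cyclopropyl]acetate | C1[C@@H](CC)[C@]1(O[Si](CC)(CC)CC)CC(=O)OC | intermediate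
18 | [(4E,7R,8E)-7-ethyl-5-methylundeca-4,8-dien-3-ylidene](triethylsilyloxy)oxonium triflate (peroxycarbenium ion, not isolated) | CC/C=C/[C@H](CC)C/C(C)=C/C(CC)=[O+]O[Si](CC)(CC)CC.[O-]S(=O)(=O)C(F)(F)F | intermediate
19 | ring-opened C3 silyloxocarbenium triflate: the 6S,4R chain with C6 bearing Et, the dienyl group and OOSiEt3, and C3 as C(CH2CO2Me)=O+SiEt3 (not isolated) | CC/C=C/[C@H](CC)C/C(C)=C/[C@](OO[Si](CC)(CC)CC)(CC)C[C@@H](CC)C(CC(=O)OC)=[O+][Si](CC)(CC)CC.[O-]S(=O)(=O)C(F)(F)F | intermediate
20 | methyl 2-[(3R,4R,6S)-4,6-diethyl-6-[(1E,4R,5E)-4-ethyl-2-methylocta-1,5-dien-1-yl]-3-(triethylsilyloxy)-1,2-dioxan-3-yl]acetate | CC/C=C/[C@H](CC)C/C(C)=C/[C@]1(CC)C[C@@H](CC)[C@](O[Si](CC)(CC)CC)(CC(=O)OC)OO1 | intermediate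
21 | (4R,6S)-4,6-diethyl-6-[(1E,4R,5E)-4-ethyl-2-methylocta-1,5-dien-1-yl]-3-(2-methoxy-2-oxoethyl)-5,6-dihydro-4H-1,2-dioxin-2-ium triflate (ring peroxycarbenium ion, not isolated) | CC/C=C/[C@H](CC)C/C(C)=C/[C@]1(CC)C[C@@H](CC)C(CC(=O)OC)=[O+]O1.[O-]S(=O)(=O)C(F)(F)F | intermediate
22 | methyl 2-[(3S,4R,6S)-4,6-diethyl-6-[(1E,4R,5E)-4-ethyl-2-methylocta-1,5-dien-1-yl]-1,2-dioxan-3-yl]acetate | CC/C=C/[C@H](CC)C/C(C)=C/[C@]1(CC)C[C@@H](CC)[C@H](CC(=O)OC)OO1 | target

Total step count: 12. Longest linear sequence: 9 steps (steps 1 to 7, then 11 and 12).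

Steps most likely to fail

1. Step 11 (Proposed new method). The σ-bond of the siloxycyclopropane may be too weak a nucleophile, so that the peroxycarbenium ion is lost to Hock-type fragmentation or to attack at its remote allyl terminus before the C–C bond forms. Facial selection at C6 may also be poor. The fallback uses known chemistry, sets out from 11 and comes back at 22. Hosomi–Sakurai allylation of the peroxyketal with trimethyl(2-methylenebutyl)silane and SnCl4 at −78 °C, as known for monoperoxy ketals, would give the homoallyl silyl peroxide F1. Hydroboration of its 1,1-disubstituted alkene with 9-BBN and oxidation with NaBO3 would give the primary alcohol F2. Dess–Martin oxidation would give the aldehyde F3, and Wittig olefination with Ph3P=CHCO2Me the E enoate F4. HF·pyridine would free the hydroperoxide F5, and Et2NH in CF3CH2OH would close the ring by 6-exo oxa-Michael addition to 22. In this fallback C6 and C4 are formed without control and the ring diastereomers are separated by chromatography.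

2. Step 6. The peroxide may add 1,4 to the alkoxy-allyl cation, after which the β-hydroperoxy enol ether closes to a five-membered peroxide; the acid may also scramble the geometry of the conjugated alkene. The fallback sets out from 8 and comes back at 11. Aprotic ketalisation (MeOSiMe3, TMSOTf cat., CH2Cl2, −78 °C) would give the dimethyl ketal 9 as an isolated compound. Trans-ketalisation with triethylsilyl hydroperoxide F6 (made from Et3SiCl and the urea–hydrogen peroxide adduct) and catalytic TMSOTf at −78 °C would exchange one methoxy group for the silylperoxy group and give 11 directly, so that no free hydroperoxide meets the dienyl cation.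

3. Step 10. Enantiofacial discrimination by the chiral zinc carbenoid may be poor on a purely aliphatic silyl enol ether. The fallback sets out from 16 and comes back at 17. Ligand-free Simmons–Smith cyclopropanation (Et2Zn, CH2I2, CH2Cl2, 0 °C) would give the racemic cis-cyclopropane F7, which would be resolved by preparative chromatography on a chiral stationary phase to give (1R,2R)-17.

Further compounds
F1 | step 11 | triethyl{[(5S,6E,9R,10E)-5,9-diethyl-7-methyl-3-methylidenetrideca-6,10-dien-5-yl]peroxy}silane | CC/C=C/[C@H](CC)C/C(C)=C/[C@](OO[Si](CC)(CC)CC)(CC)CC(=C)CC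
F2 | step 11 | (2R,4S,5E,8R,9E)-2,4,8-triethyl-6-methyl-4-(triethylsilylperoxy)dodeca-5,9-dien-1-ol | CC/C=C/[C@H](CC)C/C(C)=C/[C@](OO[Si](CC)(CC)CC)(CC)C[C@@H](CC)CO
F3 | step 11 | (2R,4S,5E,8R,9E)-2,4,8-triethyl-6-methyl-4-(triethylsilylperoxy)dodeca-5,9-dienal | CC/C=C/[C@H](CC)C/C(C)=C/[C@](OO[Si](CC)(CC)CC)(CC)C[C@@H](CC)C=O
F4 | step 11 | methyl (2E,4R,6S,7E,10R,11E)-4,6,10-triethyl-8-methyl-6-(triethylsilylperoxy)tetradeca-2,7,11-trienoate | CC/C=C/[C@H](CC)C/C(C)=C/[C@](OO[Si](CC)(CC)CC)(CC)C[C@@H](CC)/C=C/C(=O)OC
F5 | step 11 | methyl (2E,4R,6S,7E,10R,11E)-4,6,10-triethyl-6-hydroperoxy-8-methyltetradeca-2,7,11-trienoate | CC/C=C/[C@H](CC)C/C(C)=C/[C@](OO)(CC)C[C@@H](CC)/C=C/C(=O)OC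
F6 | step 6 | triethylsilyl hydroperoxide | CC[Si](CC)(CC)OO
F7 | step 10 | racemic methyl 2-[cis-2-ethyl-1-(triethylsilyloxy)cyclopropyl]acetate | CCC1CC1(O[Si](CC)(CC)CC)CC(=O)OC
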